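The reckoning for this flask is best done in coupling partner per substrate, not in minutes. The uptake, charged [coupling partner] over charged [substrate] (the feed ratio), is here 1.30. If coupling partner is the limiting reagent and is used up, then mono adduct + 2 bis adduct + 3 tris adduct, as fractions of substrate charged, equals the uptake. Since substrate and the three adducts sum to one, tris adduct = uptake + mono adduct + 2 substrate − 2.

| flask | substrate | coupling partner | remark | time |
|---|---|---|---|---|
| noon | 0.34 mM | 0.65 mM | run made earlier |  |
| dawn | 0.75 mM | 0.65 mM | run made earlier |  |
| summer | 0.50 mM | 0.98 mM | run made earlier |  |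
| flask | 0.50 mM | 0.650 mM |  | 2.0 h |

| run | time / min | substrate / % | mono adduct / % |
|---|---|---|---|
| noon | 10.0 | 14.3 | 57.1 |
| noon | 20.0 | 6.0 | 54.2 |
| noon | 30.0 | 3.5 | 50.1 |
| noon | 60.0 | 2.0 | 44.1 |
| noon | 120 | 1.2 | 42.0 |
| dawn | 25.0 | 28.0 | 61.9 |
| dawn | 50.0 | 27.9 | 62.1 |
| dawn | 80.0 | 27.4 | 62.0 |
| dawn | 90.0 | 27.2 | 61.9 |
| dawn | 120 | 27.6 | 61.6 |
| summer | 10.0 | 8.4 | 63.7 |
| summer | 20.0 | 2.9 | 58.4 |
| summer | 30.0 | 1.4 | 53.3 |
| summer | 60.0 | 0.2 | 46.6 |
| summer | 120 | 0.4 | 45.9 |

(each reading ± 0.3 percentage points)

- a reading or a percentage of mono adduct counts all its forms, free or not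

- substrate at 2.0 h, in percent of the substrate charged
- mono adduct at 2.0 h, in percent of the substrate charged
- bis adduct at 2.0 h, in percent of the substrate charged
- tris adduct at 2.0 h, in percent of the substrate charged

Dawn, with the same 0.65 mM of coupling partner, is flat from 25.0 min and still holds 27.6 % of substrate at 120 min, so coupling partner appears to end that run, and 2.0 h is longer than that first reading.

Summer looks nearly like this flask, with the same 0.50 mM of substrate, but its uptake is 1.96. At 10.0 min summer holds 8.4 % substrate and 63.7 % mono adduct, leaving 27.9 % for bis and tris adduct, so its uptake so far lies between 1.19 and 1.47. At 20.0 min it is at least 1.36. On summer's path, then, the flask's 1.30 falls near the first reading and before the second.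

Between those readings substrate drops 5.5 percentage points, yet mono adduct, though fed by it, drops 5.3 points. On these readings, mono adduct in summer is being consumed about twice as fast as substrate. Summer has 0.660 more uptake than the flask and reads 45.9 % mono adduct at 120 min, while the flask should stop earlier. This reckoning takes substrate near 8.4 % and mono adduct near 63.7 %, and the balance then gives tris adduct 10.5 % and bis adduct 17.4 %.

The forecast says 10 % substrate, 64 % mono adduct, 12 % bis adduct and 14 % tris adduct, more tris adduct than this reckoning, holding that “Two hours is ample to reach exhaustion”.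

At 2.0 h the flask gives 8.52 % substrate, 66.2 % mono adduct, 12.1 % bis adduct and 13.2 % tris adduct, with 0.00998 % of its charge of coupling partner left.

    crystals ⇌ mono adduct, rate k1*(cs1 - [mono adduct]) while solid is left; crystals form when [mono adduct] > cs1 (solubility = 0.0140 mM, k = 0.180 s⁻¹)
    coupling partner + mono adduct → bis adduct + by-product (k = 28.0 L mol⁻¹ s⁻¹)
    substrate + coupling partner → mono adduct + by-product (k = 8.90 L mol⁻¹ s⁻¹)
    coupling partner + bis adduct → tris adduct + by-product (k = 5.60 L mol⁻¹ s⁻¹)

Mono adduct stands 2.5 points above the summer reading used, and the flask's own substrate and mono adduct return 13.2 % tris adduct through the balance at uptake 1.30. The neighbour charged with 0.85 mM of substrate has uptake 0.765, below one, so at least 23.5 % of its substrate has to remain. It ends with 34.3 % substrate, 57.5 % mono adduct and 0 % of coupling partner. From those two amounts the balance gives 2.51 % tris adduct, and that neighbour holds 2.51 %.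

The earlier runs and the new flask stem from a simulated flask for an exercise.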